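The constants of both steps are hidden, so they must be read from the grey and red runs, which differ in their reagent charge, as the new flasks do.

| flask | starting material | reagent | second substrate | remark | time |
|---|---|---|---|---|---|
| grey | 10 mM | 2 mM | 50 mM | run made earlier |  |
| red | 10 mM | 27 mM | 50 mM | run made earlier |  |
| alpha | 10 mM | 2.50 mM | 50.0 mM |  | 6.0 h |
| gamma | 10 mM | 20.0 mM | 50.0 mM |  | 6.0 h |
| theta | 10 mM | 10.0 mM | 50.0 mM |  | 6.0 h |
| epsilon | 10 mM | 5.00 mM | 50.0 mM |  | 6.0 h |
| eta | 10 mM | 30.0 mM | 50.0 mM |  | 6.0 h |
| beta | 10 mM | 3.00 mM | 50.0 mM |  | 6.0 h |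

| run | time / h | target / % | starting material / % |
|---|---|---|---|
| grey | 0.417 | 2.0 | 97.3 |
| grey | 1.33 | 4.0 | 97.1 |
| grey | 2.00 | 7.1 | 93.8 |
| grey | 3.00 | 6.2 | 91.7 |
| grey | 5.00 | 10.9 | 90.2 |
| grey | 6.00 | 12.0 | 88.5 |
| red | 0.417 | 20.7 | 80.3 |
| red | 1.33 | 46.4 | 52.4 |
| red | 2.00 | 59.3 | 42.9 |
| red | 3.00 | 70.6 | 29.2 |
| red | 5.00 | 82.5 | 17.3 |
| red | 6.00 | 86.1 | 12.3 |

(each reading ± 1 percentage point)

- the flasks by amount of target, in percent of the starting material charged, highest first, at 6.0 h (alpha / gamma / theta / epsilon / eta / beta)
- the same order at 25 h (alpha / gamma / theta / epsilon / eta / beta)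
- the amount of target, in percent of the starting material charged of the flask you put first, at 6.0 h
- the amount of target, in percent of the starting material charged of the flask you put last, at 6.0 h

The rate constant k of starting material + reagent comes from the first red reading, taken as pseudo-first-order decay at the charged reagent: k = 0.0195 mM⁻¹ h⁻¹. Between 3.00 h and 6.00 h the starting material in red decays at λ = 0.288 h⁻¹, so λ/k gives 14.8 mM of free reagent. The reagent not in target over that stretch of red is 19.2 mM.

The free share f is free reagent divided by reagent not in target; the rest stands as second product. Red gives f = 0.772.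

The grey run is a second way. Its 88.5% of starting material at 6.00 h gives, with the same k, a mean free reagent of 1.04 mM, out of 1.40 mM not in target, so f = 0.746. Beyond k the two ways share no reading, and k cancels from the ratio of their two values of f. Their gap is 3.28% of f, while the conversion in grey, 11.5%, is read to 1 percentage point. Their mean, f = 0.759, is the quantity carried forward.

The reckoning here takes target as X = 1 − exp(−k f R t), where R is the charge less half the target of the previous round. In eta, R at the full charge gives 93.0%, and a second round gives 89.5%. In alpha the rounds swing: 19.9%, 12.5%, 15.3%. At fixed f the reckoning ranks the flasks by charge, eta first and alpha last.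

The forecast gives eta > gamma > theta > epsilon > beta > alpha at 6.0 h, eta > gamma > theta > epsilon > beta > alpha at 25 h, 89.5% for the first flask and 14.7% for the last. Its ground for the later order: “More reagent always gives more target”.

The flasks give eta > gamma > theta > epsilon > beta > alpha at 6.0 h and eta > gamma > theta > epsilon > beta > alpha at 25 h, with 89.1% of target in eta and 14.7% in alpha at 6.0 h.

    starting material + reagent ⇌ target (K = 1300 L mol⁻¹, k = 0.390 L mol⁻¹ min⁻¹)
    second substrate + reagent ⇌ second product (K = 6.90 L mol⁻¹, k = 0.160 L mol⁻¹ min⁻¹)

In eta at 6.00 h the second step by itself relaxes, both ways together, with a half-life of 0.351 h, shorter than the 1.65 h of the target step by itself, and the free share stands at 0.761. With 7.5 mM of reagent in the neighbouring flask, otherwise as eta, the carried f gives rounds of 48.6%, 36.2% and 39.6%. That flask gives 39.3% of target.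

(The readings are simulated from invented constants, noise included.)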